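**Plan**

1. Retrosynthesis: the three MOM ethers and a 1,3-dithiane mask on C4 come off last; ring C is then cut at C3–C4 and at O1–C8a, giving a lithiated 2-aryl-1,3-dithiane (ring A carrying C4) and an (R)-aryl oxirane (ring B carrying C2, C3 and O1).
2. Enabling feature: in ring C the carbonyl carbon C4 and the ring oxygen O1 are 1,3-related across C3–C2, which is the pattern of a ring-opened epoxide, and C8a lies ortho to C4a, the carbon that already bears C4; an acyl-anion equivalent at C4 and a fluoride at C8a can therefore take up C3 and O1 of one epoxide in turn.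
3. Ring B fragment, forward: regioselective O-methylation of a bromocatechol ester, MOM protection, Stille prenylation, ester to chloromethyl ketone, asymmetric transfer hydrogenation with epoxide closure.
4. Ring A fragment, forward: Vilsmeier formylation of 5-fluororesorcinol, dithiane formation, MOM protection.
5. Union: the dithiane anion opens the epoxide and the released alkoxide closes ring C by intramolecular SNAr in the same flask; dithiane hydrolysis and MOM removal finish the route.
6. Stereochemistry: the only stereocentre, C2 (S), is set by the (S,S)-TsDPEN rhodium transfer hydrogenation (R chlorohydrin, R epoxide) and its C–O bond is never broken afterwards; the C4 carbonyl is unmasked only after the last basic step.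

Key step: step 9

Remark: the target as drawn is the (2S)-flavanone; because a free flavanone epimerises at C2 by base-induced ring opening, the carbonyl is kept as a dithiane through all basic operations. Compounds 1 and 9 are taken as commercially available.

**Route**

Step 1
Reactants: 1 methyl 3-bromo-4,5-dihydroxybenzoate
Product: 2 methyl 3-bromo-5-hydroxy-4-methoxybenzoate
Conditions: MeI (1.05 equiv), Li2CO3 (1.1 equiv), DMF, 40 °C
Reagents that add atoms: iodomethane, CI
Why: The 4-OH, para to the ester and ortho to bromine, is the more acidic phenol, so one equivalent of weak base should form mainly its phenoxide, which is methylated (regioselective Williamson ether synthesis).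

Step 2
Reactants: 2 methyl 3-bromo-5-hydroxy-4-methoxybenzoate
Product: 3 methyl 3-bromo-4-methoxy-5-(methoxymethoxy)benzoate
Conditions: MOMCl, i-Pr2NEt, CH2Cl2, 0 °C → rt
Reagents that add atoms: chloromethyl methyl ether, COCCl
Why: O-Alkylation of the remaining phenol should give the MOM ether, which withstands the organometallic and basic steps ahead and is removed by acid at the end (acetal protection of a phenol).

Step 3
Reactants: 3 methyl 3-bromo-4-methoxy-5-(methoxymethoxy)benzoate
Product: 4 methyl 4-methoxy-3-(methoxymethoxy)-5-(3-methylbut-2-en-1-yl)benzoate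
Conditions: tributyl(3-methylbut-2-en-1-yl)stannane, Pd(PPh3)4 (5 mol%), DMF, 100 °C
Reagents that add atoms: tributyl(3-methylbut-2-en-1-yl)stannane, CCCC[Sn](CCCC)(CCCC)CC=C(C)C
Why: Stille coupling, in which zerovalent palladium inserts into the aryl C–Br bond, the prenyl group is transferred from tin and reductive elimination at the less hindered allyl terminus should give the linear prenyl arene while ester and MOM ether stay untouched.

Step 4
Reactants: 4 methyl 4-methoxy-3-(methoxymethoxy)-5-(3-methylbut-2-en-1-yl)benzoate
Product: 6 2-chloro-1-[4-methoxy-3-(methoxymethoxy)-5-(3-methylbut-2-en-1-yl)phenyl]ethan-1-one, via lithium hemiketal adduct 5 (not isolated)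
Conditions: ICH2Cl (1.5 equiv), MeLi·LiBr (1.4 equiv), THF, −78 °C; then AcOH, −78 °C → rt
Reagents that add atoms: chloroiodomethane, ClCI
Why: Chloromethyllithium, formed by iodine–lithium exchange in the presence of the ester, should add once to give a tetrahedral lithium hemiketal that is stable at −78 °C and collapses to the chloromethyl ketone only on acidic quench (carbenoid homologation of an ester).

Step 5
Reactants: 6 2-chloro-1-[4-methoxy-3-(methoxymethoxy)-5-(3-methylbut-2-en-1-yl)phenyl]ethan-1-one
Product: 8 (2R)-2-[4-methoxy-3-(methoxymethoxy)-5-(3-methylbut-2-en-1-yl)phenyl]oxirane, via (R)-chlorohydrin 7 (not isolated)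
Conditions: Cp*RhCl[(S,S)-TsDPEN] (0.5 mol%), HCO2H/Et3N (5:2), EtOAc, rt; then 2 M aq. NaOH, i-PrOH, 0 °C → rt
Reagents that add atoms: none
Why: Noyori-type asymmetric transfer hydrogenation with the (S,S)-TsDPEN rhodium hydride should reduce the aryl ketone in the sense that gives (S)-1-phenylethanol from acetophenone, which here is the (R)-chlorohydrin because CH2Cl outranks aryl, and the alkoxide then closes the epoxide by intramolecular SN2 at CH2 without touching the stereocentre or the prenyl alkene.

Step 6
Reactants: 9 5-fluorobenzene-1,3-diol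
Product: 11 2-fluoro-4,6-dihydroxybenzaldehyde, via aryl iminium chloride 10 (not isolated)
Conditions: POCl3, DMF, MeCN, 0 °C → rt; then H2O, 50 °C
Reagents that add atoms: N,N-dimethylformamide, CN(C)C=O; water, O
Why: Vilsmeier–Haack formylation should occur para to one hydroxyl and ortho to the other, at the carbon next to fluorine, as with resorcinol and orcinol, and not at the more crowded carbon between the two hydroxyls.

Step 7
Reactants: 11 2-fluoro-4,6-dihydroxybenzaldehyde
Product: 12 2-(2-fluoro-4,6-dihydroxyphenyl)-1,3-dithiane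
Conditions: propane-1,3-dithiol, BF3·OEt2 (cat.), THF/CH2Cl2, 0 °C → rt
Reagents that add atoms: propane-1,3-dithiol, SCCCS
Why: Lewis-acid-catalysed dithioacetalisation of the aldehyde, placed before MOM protection because the Lewis acid and thiol would cleave MOM ethers.

Step 8
Reactants: 12 2-(2-fluoro-4,6-dihydroxyphenyl)-1,3-dithiane
Product: 13 2-[2-fluoro-4,6-bis(methoxymethoxy)phenyl]-1,3-dithiane
Conditions: MOMCl (2.5 equiv), i-Pr2NEt (3 equiv), CH2Cl2, 0 °C → rt
Reagents that add atoms: chloromethyl methyl ether, COCCl
Why: Both phenols should be O-alkylated to MOM ethers, which tolerate n-BuLi and hot alkoxide and leave the dithiane C–H as the most acidic site (acetal protection of phenols).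

Step 9
Reactants: 13 2-[2-fluoro-4,6-bis(methoxymethoxy)phenyl]-1,3-dithiane; 8 (2R)-2-[4-methoxy-3-(methoxymethoxy)-5-(3-methylbut-2-en-1-yl)phenyl]oxirane
Product: 16 (2S)-2-[4-methoxy-3-(methoxymethoxy)-5-(3-methylbut-2-en-1-yl)phenyl]-5,7-bis(methoxymethoxy)-2,3-dihydrospiro[chromene-4,2'-[1,3]dithiane], via lithiated dithiane 14 (not isolated), via lithium alkoxide 15 (not isolated)
Conditions: n-BuLi (1.0 equiv), THF, −78 → −30 °C; 8, −78 °C → rt; then DMPU, 65 °C
Reagents that add atoms: none
Why: Deprotonation of 13 at the dithiane C–H gives the acyl-anion equivalent 14, which opens oxirane 8 by SN2 attack at its unsubstituted CH2 (C3–C4 bond); the lithium alkoxide 15 thus released on C2 then displaces the fluoride ortho to the dithiane-bearing carbon by intramolecular addition–elimination (O1–C8a bond), with lithium assisting loss of fluoride. The closest known reaction types are the Corey–Seebach opening of terminal epoxides by 2-aryl-2-lithio-1,3-dithianes and the intramolecular SNAr etherification of non-activated 3-(2-fluoroaryl)propanols to chromans, here run in one flask. Ring C closes in a 6-exo-trig addition–elimination at C8a, helped by the fully substituted C4 and by the two alkoxy groups meta to the C–F carbon, which activate it inductively without donating to it by resonance. No stereocentre is created: C2 is brought in from 8 and keeps its configuration because its C–O bond is never broken, and with C4 masked there is no acidic C3–H, so neither retro-aldol nor retro-oxa-Michael scrambling is possible under the basic conditions. The step needs attack at the epoxide CH2 and not at the benzylic carbon, which the bulk of the tertiary carbanion and the absence of a Lewis acid should secure, and metalation of the dithiane C–H and not of the ring C–H next to fluorine, which its higher acidity and the use of exactly one equivalent of n-BuLi at −78 °C should secure.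

Step 10
Reactants: 16 (2S)-2-[4-methoxy-3-(methoxymethoxy)-5-(3-methylbut-2-en-1-yl)phenyl]-5,7-bis(methoxymethoxy)-2,3-dihydrospiro[chromene-4,2'-[1,3]dithiane]
Product: 17 (2S)-2-[4-methoxy-3-(methoxymethoxy)-5-(3-methylbut-2-en-1-yl)phenyl]-5,7-bis(methoxymethoxy)-2,3-dihydro-4H-chromen-4-one
Conditions: MeI (excess), CaCO3, MeCN/H2O (4:1), 45 °C
Reagents that add atoms: water, O
Why: Alkylative dithiane hydrolysis, in which S-methylation turns sulfur into a leaving group and the thionium ion stabilised by electron-rich ring A is trapped by water, under buffered non-oxidative conditions that should spare the prenyl alkene, the MOM ethers and the C2 stereocentre.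

Step 11
Reactants: 17 (2S)-2-[4-methoxy-3-(methoxymethoxy)-5-(3-methylbut-2-en-1-yl)phenyl]-5,7-bis(methoxymethoxy)-2,3-dihydro-4H-chromen-4-one
Product: 18 (2S)-5,7-dihydroxy-2-[3-hydroxy-4-methoxy-5-(3-methylbut-2-en-1-yl)phenyl]-2,3-dihydro-4H-chromen-4-one
Conditions: 3 M aq. HCl/MeOH (1:4), 45 °C
Reagents that add atoms: none
Why: Acid-catalysed acetal exchange should remove all three MOM ethers, since flavanones hold their C2 configuration in dilute acid and the prenyl group has no ortho hydroxyl to cyclise onto.

**Compound list**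

1 | methyl 3-bromo-4,5-dihydroxybenzoate | COC(=O)c1cc(O)c(O)c(Br)c1 | starting material
2 | methyl 3-bromo-5-hydroxy-4-methoxybenzoate | COC(=O)c1cc(O)c(OC)c(Br)c1 | intermediate
3 | methyl 3-bromo-4-methoxy-5-(methoxymethoxy)benzoate | COC(=O)c1cc(OCOC)c(OC)c(Br)c1 | intermediate
4 | methyl 4-methoxy-3-(methoxymethoxy)-5-(3-methylbut-2-en-1-yl)benzoate | COC(=O)c1cc(OCOC)c(OC)c(CC=C(C)C)c1 | intermediate
5 | lithium 2-chloro-1-methoxy-1-[4-methoxy-3-(methoxymethoxy)-5-(3-methylbut-2-en-1-yl)phenyl]ethan-1-olate (hemiketal adduct, not isolated) | [Li]OC(OC)(CCl)c1cc(OCOC)c(OC)c(CC=C(C)C)c1 | intermediate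
6 | 2-chloro-1-[4-methoxy-3-(methoxymethoxy)-5-(3-methylbut-2-en-1-yl)phenyl]ethan-1-one | O=C(CCl)c1cc(OCOC)c(OC)c(CC=C(C)C)c1 | intermediate
7 | (1R)-2-chloro-1-[4-methoxy-3-(methoxymethoxy)-5-(3-methylbut-2-en-1-yl)phenyl]ethan-1-ol (not isolated) | O[C@@H](CCl)c1cc(OCOC)c(OC)c(CC=C(C)C)c1 | intermediate
8 | (2R)-2-[4-methoxy-3-(methoxymethoxy)-5-(3-methylbut-2-en-1-yl)phenyl]oxirane | C1O[C@@H]1c1cc(OCOC)c(OC)c(CC=C(C)C)c1 | intermediate
9 | 5-fluorobenzene-1,3-diol | Oc1cc(O)cc(F)c1 | starting material
10 | N-[(2-fluoro-4,6-dihydroxyphenyl)methylidene]-N-methylmethanaminium chloride (not isolated) | C[N+](C)=Cc1c(O)cc(O)cc1F.[Cl-] | intermediate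
11 | 2-fluoro-4,6-dihydroxybenzaldehyde | O=Cc1c(O)cc(O)cc1F | intermediate
12 | 2-(2-fluoro-4,6-dihydroxyphenyl)-1,3-dithiane | Oc1cc(O)c(C2SCCCS2)c(F)c1 | intermediate
13 | 2-[2-fluoro-4,6-bis(methoxymethoxy)phenyl]-1,3-dithiane | COCOc1cc(OCOC)c(C2SCCCS2)c(F)c1 | intermediate
14 | 2-[2-fluoro-4,6-bis(methoxymethoxy)phenyl]-2-lithio-1,3-dithiane (not isolated) | [Li]C1(SCCCS1)c1c(F)cc(OCOC)cc1OCOC | intermediate
15 | lithium (1S)-2-{2-[2-fluoro-4,6-bis(methoxymethoxy)phenyl]-1,3-dithian-2-yl}-1-[4-methoxy-3-(methoxymethoxy)-5-(3-methylbut-2-en-1-yl)phenyl]ethan-1-olate (not isolated) | [Li]O[C@@H](CC1(SCCCS1)c1c(F)cc(OCOC)cc1OCOC)c1cc(OCOC)c(OC)c(CC=C(C)C)c1 | intermediate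
16 | (2S)-2-[4-methoxy-3-(methoxymethoxy)-5-(3-methylbut-2-en-1-yl)phenyl]-5,7-bis(methoxymethoxy)-2,3-dihydrospiro[chromene-4,2'-[1,3]dithiane] | COc1c(OCOC)cc([C@@H]2CC3(SCCCS3)c3c(OCOC)cc(OCOC)cc3O2)cc1CC=C(C)C | intermediate
17 | (2S)-2-[4-methoxy-3-(methoxymethoxy)-5-(3-methylbut-2-en-1-yl)phenyl]-5,7-bis(methoxymethoxy)-2,3-dihydro-4H-chromen-4-one | COc1c(OCOC)cc([C@@H]2CC(=O)c3c(OCOC)cc(OCOC)cc3O2)cc1CC=C(C)C | intermediate
18 | (2S)-5,7-dihydroxy-2-[3-hydroxy-4-methoxy-5-(3-methylbut-2-en-1-yl)phenyl]-2,3-dihydro-4H-chromen-4-one | COc1c(O)cc([C@@H]2CC(=O)c3c(O)cc(O)cc3O2)cc1CC=C(C)C | target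

**Step count**

Total: 11 steps. Longest linear sequence: 8 steps (steps 1 to 5, then 9, 10 and 11).

**Steps most likely to fail**

Step 9. The hindered tertiary dithianyl anion may open the oxirane only slowly. More seriously, the tethered lithium alkoxide may fail to displace fluoride from the carbonyl-free, electron-rich ring before side reactions set in, such as ring lithiation next to fluorine followed by loss of LiF. The fallback inverts the order of unmasking and ring closure, so that the C–F bond is attacked only when an ortho carbonyl activates it. It sets out from 13 and 8, which are joined as in step 9 but quenched with water at room temperature to give the alcohol (1S)-2-{2-[2-fluoro-4,6-bis(methoxymethoxy)phenyl]-1,3-dithian-2-yl}-1-[4-methoxy-3-(methoxymethoxy)-5-(3-methylbut-2-en-1-yl)phenyl]ethan-1-ol F1. Hydrolysis with MeI and CaCO3 in aqueous MeCN then gives the hydroxy ketone (3S)-1-[2-fluoro-4,6-bis(methoxymethoxy)phenyl]-3-hydroxy-3-[4-methoxy-3-(methoxymethoxy)-5-(3-methylbut-2-en-1-yl)phenyl]propan-1-one F2. Ring C is closed by carbonyl-activated SNAr with K2CO3 in DMF at 0 °C to room temperature, kept short and cold to limit retro-aldol cleavage, and the route is rejoined at 17.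

Step 10. Hydrolysis of the congested spiro-dithiane may be slow, and forcing it may cause ionisation at C4, followed by elimination or by loss of MOM groups under the acid formed. The fallback activates one sulfur by oxidation instead of alkylation and merges unmasking with deprotection. It sets out from 16, which is oxidised with NaIO4 (1 equiv) in MeOH/H2O at 0 °C to the monosulfoxide (2S)-2-[4-methoxy-3-(methoxymethoxy)-5-(3-methylbut-2-en-1-yl)phenyl]-5,7-bis(methoxymethoxy)-2,3-dihydrospiro[chromene-4,2'-[1,3]dithiane] 1'-oxide F3, a mixture of diastereomers at sulfur and C4. Aqueous HCl in MeOH at 45 °C should then hydrolyse the dithioacetal S-oxide to the ketone and remove the three MOM ethers in the same operation, and the route is rejoined at 18.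

Step 6. Formylation may take place in part at the carbon between the two hydroxyls (para to fluorine), giving regioisomers that must be separated. The fallback fixes the site by bromination of the bulkier bis-ether and brings in the dithiane carbon as an electrophile. It sets out from 9, which is protected with MOMCl and i-Pr2NEt to 1-fluoro-3,5-bis(methoxymethoxy)benzene F4. NBS in MeCN at 0 °C should then brominate para to one MOM ether and next to fluorine, giving 2-bromo-1-fluoro-3,5-bis(methoxymethoxy)benzene F5. Bromine–magnesium exchange with i-PrMgCl·LiCl in THF at 0 °C gives [2-fluoro-4,6-bis(methoxymethoxy)phenyl]magnesium chloride F6, which does not readily lose fluoride. It is alkylated with 2-chloro-1,3-dithiane F7, freshly made from 1,3-dithiane and N-chlorosuccinimide, and the route is rejoined at 13.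

**Further compounds**

F1 | step 9 | (1S)-2-{2-[2-fluoro-4,6-bis(methoxymethoxy)phenyl]-1,3-dithian-2-yl}-1-[4-methoxy-3-(methoxymethoxy)-5-(3-methylbut-2-en-1-yl)phenyl]ethan-1-ol | O[C@@H](CC1(SCCCS1)c1c(F)cc(OCOC)cc1OCOC)c1cc(OCOC)c(OC)c(CC=C(C)C)c1
F2 | step 9 | (3S)-1-[2-fluoro-4,6-bis(methoxymethoxy)phenyl]-3-hydroxy-3-[4-methoxy-3-(methoxymethoxy)-5-(3-methylbut-2-en-1-yl)phenyl]propan-1-one | O[C@@H](CC(=O)c1c(F)cc(OCOC)cc1OCOC)c1cc(OCOC)c(OC)c(CC=C(C)C)c1
F3 | step 10 | (2S)-2-[4-methoxy-3-(methoxymethoxy)-5-(3-methylbut-2-en-1-yl)phenyl]-5,7-bis(methoxymethoxy)-2,3-dihydrospiro[chromene-4,2'-[1,3]dithiane] 1'-oxide (configuration at sulfur and C4 not defined) | COc1c(OCOC)cc([C@@H]2CC3(SCCCS3=O)c3c(OCOC)cc(OCOC)cc3O2)cc1CC=C(C)C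
F4 | step 6 | 1-fluoro-3,5-bis(methoxymethoxy)benzene | COCOc1cc(F)cc(OCOC)c1
F5 | step 6 | 2-bromo-1-fluoro-3,5-bis(methoxymethoxy)benzene | COCOc1cc(OCOC)c(Br)c(F)c1
F6 | step 6 | [2-fluoro-4,6-bis(methoxymethoxy)phenyl]magnesium chloride | Cl[Mg]c1c(F)cc(OCOC)cc1OCOC
F7 | step 6 | 2-chloro-1,3-dithiane | ClC1SCCCS1
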